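The quinone ring is cut at C4–C5. Ring atoms C1(=O)–C2(O)=C3(hexadecyl)–C4(=O) are a ring-opened, squarate-derived cyclobutenone and C5(OMe)=C6(H) is methoxyethyne. This four-plus-two partition of the six-membered ring, with oxygen on C1, C2, C4 and C5, is the feature exploited. Thermolysis of a 4-hydroxy-4-(methoxyethynyl)cyclobutenone opens the four-membered ring to an enynylketene that closes onto the alkyne, forming C4–C5 and the complete quinone in one operation with the substitution pattern fixed beforehand. The precursor is racemic 2-hexadecyl-4-hydroxy-4-(methoxyethynyl)-3-isopropoxycyclobut-2-en-1-one; the isopropyl group masks the C2 hydroxyl and is cleaved last.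

Key step: step 4

Remark: the target is achiral; the only stereocentre on the route (the carbinol carbon of 4 and 9) is racemic and is destroyed, and methoxyethyne is treated as not purchasable and is therefore made in step 2.

Step 1
Reactants: 1 1-bromohexadecane; 2 diisopropyl squarate (3,4-di(propan-2-yloxy)cyclobut-3-ene-1,2-dione)
Product: 5 3-hexadecyl-4-(propan-2-yloxy)cyclobut-3-ene-1,2-dione, via hexadecylmagnesium bromide 3 (not isolated), via squarate 1,2-adduct 4 (not isolated)
Conditions: Mg, THF, 50 °C; add to 2, THF, −78 °C; 1 M HCl quench; crude: conc. HCl (cat.), CH2Cl2, rt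
Reagents that add atoms: none
Why: Grignard 1,2-addition should stop after one carbonyl because the magnesium alkoxide of 4 is a deactivated vinylogous ester, and acid then transposes the carbinol oxygen onto the neighbouring enol-ether carbon and collapses the hemiketal with loss of propan-2-ol to unveil the alkylcyclobutenedione; the carbinol centre of 4 is racemic and vanishes here.

Step 2
Reactants: 6 chloroacetaldehyde dimethyl acetal (2-chloro-1,1-dimethoxyethane)
Product: 7 methoxyethyne (methoxyacetylene), collected as a cold THF solution
Conditions: NaNH2 (3.3 equiv), liq. NH3, −33 °C; evaporate NH3; cold brine, −20 °C; distil into THF at −78 °C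
Reagents that add atoms: none
Why: Sodium amide should effect twofold β-elimination (methanol, then hydrogen chloride) and deprotonation to the sodium acetylide, which cold hydrolysis releases as the volatile alkyne (the classical sodamide dehydrohalogenation route to 1-alkoxyalkynes); isolating the alkyne keeps the acetylide of step 3 free of amines and alkoxides that would attack the vinylogous ester of 5.

Step 3
Reactants: 7 methoxyethyne; 5 3-hexadecyl-4-(propan-2-yloxy)cyclobut-3-ene-1,2-dione
Product: 9 racemic 2-hexadecyl-4-hydroxy-4-(methoxyethynyl)-3-(propan-2-yloxy)cyclobut-2-en-1-one, via lithium methoxyacetylide 8 (not isolated)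
Conditions: 7 (1.2 equiv), n-BuLi (1.1 equiv), THF, −78 °C; add to 5, THF, −78 °C; sat. aq. NH4Cl at −78 °C; pH 7 work-up; Et3N-deactivated SiO2
Reagents that add atoms: none
Why: Acetylide 1,2-addition should occur at carbonyl C1, next to the isopropoxy-bearing C4, because carbonyl C2 is deactivated as a vinylogous ester; the new quaternary carbinol centre forms as a racemate, which is harmless because step 4 erases it, and the cold neutral quench avoids Meyer–Schuster-type rearrangement of the ynol-ether carbinol.

Step 4
Reactants: 9 racemic 2-hexadecyl-4-hydroxy-4-(methoxyethynyl)-3-(propan-2-yloxy)cyclobut-2-en-1-one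
Product: 11 3-hexadecyl-5-methoxy-2-(propan-2-yloxy)cyclohexa-2,5-diene-1,4-dione, via enynylketene 10 (not isolated)
Conditions: PhMe (degassed, 0.02 M), 110 °C
Reagents that add atoms: none
Why: Heating should open the cyclobutenone C1–C4 bond by 4π-conrotatory cleavage with the donor hydroxyl rotating outward, so that the methoxyethynyl group lies cis to the ketene in 10. The ketene carbon (quinone C4) then bonds to the methoxy-bearing alkyne carbon (quinone C5) to give an aryl/phenoxyl diradical or its zwitterionic counterpart, and transfer of the hydroxyl hydrogen to C6 delivers the quinone directly; this is the Moore rearrangement of 4-alkynyl-4-hydroxycyclobutenones, driven by release of ring strain. The six-membered ring is closed stepwise and not pericyclically, by C4–C5 bond formation between the ketene carbon and the distal alkyne carbon, with C1–C4 coming from the cyclobutenone and C5–C6 from the alkyne. No stereocentre is formed and the carbinol centre of 9 is erased. The step needs six-ring closure to win over five-ring closure onto the proximal alkyne carbon, which would lead to a methoxymethylene-cyclopentenedione; the small methoxy terminus gives little stabilisation or steric bias to an exocyclic vinyl radical, the free hydroxyl is an internal hydrogen donor, and methoxy, unlike ethoxy or tert-butoxy, cannot lose an alkene by retro-ene fragmentation at this temperature. The 2-isopropoxy, 3-hexadecyl, 5-methoxy pattern follows from the connectivity of 9 and needs no control.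

Step 5
Reactants: 11 3-hexadecyl-5-methoxy-2-(propan-2-yloxy)cyclohexa-2,5-diene-1,4-dione
Product: 12 3-hexadecyl-2-hydroxy-5-methoxycyclohexa-2,5-diene-1,4-dione
Conditions: BCl3 (1 M in CH2Cl2, 2 equiv), CH2Cl2, −78 → −20 °C; then H2O
Reagents that add atoms: none
Why: Lewis-acid ether cleavage, in which BCl3 bound to the quinone oxygen should ionise the secondary O–isopropyl bond (SN1-like, chloride capture) far faster than the primary O–methyl bond, which can only cleave by slow SN2 attack at this temperature; hydrolysis of the boron ester then frees the hydroxyquinone.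

Compound list
1 | 1-bromohexadecane | CCCCCCCCCCCCCCCCBr | starting material
2 | diisopropyl squarate (3,4-di(propan-2-yloxy)cyclobut-3-ene-1,2-dione) | CC(C)OC1=C(OC(C)C)C(=O)C1=O | starting material
3 | hexadecylmagnesium bromide | CCCCCCCCCCCCCCCC[Mg]Br | intermediate (not isolated)
4 | racemic 4-hexadecyl-4-hydroxy-2,3-di(propan-2-yloxy)cyclobut-2-en-1-one | CCCCCCCCCCCCCCCCC1(O)C(OC(C)C)=C(OC(C)C)C1=O | intermediate (not isolated)
5 | 3-hexadecyl-4-(propan-2-yloxy)cyclobut-3-ene-1,2-dione | CCCCCCCCCCCCCCCCC1=C(OC(C)C)C(=O)C1=O | intermediate
6 | chloroacetaldehyde dimethyl acetal (2-chloro-1,1-dimethoxyethane) | COC(CCl)OC | starting material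
7 | methoxyethyne (methoxyacetylene) | COC#C | intermediate
8 | lithium methoxyacetylide | [Li]C#COC | intermediate (not isolated)
9 | racemic 2-hexadecyl-4-hydroxy-4-(methoxyethynyl)-3-(propan-2-yloxy)cyclobut-2-en-1-one | CCCCCCCCCCCCCCCCC1=C(OC(C)C)C(O)(C#COC)C1=O | intermediate
10 | (3Z)-2-hexadecyl-4-hydroxy-6-methoxy-3-(propan-2-yloxy)hexa-1,3-dien-5-yn-1-one (enynylketene) | CCCCCCCCCCCCCCCCC(=C=O)/C(OC(C)C)=C(/O)C#COC | intermediate (not isolated)
11 | 3-hexadecyl-5-methoxy-2-(propan-2-yloxy)cyclohexa-2,5-diene-1,4-dione | CCCCCCCCCCCCCCCCC1=C(OC(C)C)C(=O)C=C(OC)C1=O | intermediate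
12 | 3-hexadecyl-2-hydroxy-5-methoxycyclohexa-2,5-diene-1,4-dione | CCCCCCCCCCCCCCCCC1=C(O)C(=O)C=C(OC)C1=O | target

Total step count: 5
Longest linear sequence: 4 (steps 1, 3, 4 and 5); step 2 is a one-step side branch.

Steps most likely to fail

Step 4. The enynylketene may close the five-membered way, by bond formation to the proximal alkyne carbon, or the ynol ether may polymerise before the four-membered ring opens. The fallback sets out from 9 and first reduces the alkyne to the alkene. Semi-hydrogenation (H2, Pd/CaCO3 poisoned with Pb(OAc)2, quinoline, EtOAc, 0 °C) should give the enol ether 2-hexadecyl-4-hydroxy-4-[(Z)-2-methoxyethenyl]-3-(propan-2-yloxy)cyclobut-2-en-1-one F1. Heating F1 in PhMe at 110 °C should open the ring to a dienylketene that can only close by 6π-electrocyclisation, and tautomerisation should give the hydroquinone 2-hexadecyl-6-methoxy-3-(propan-2-yloxy)benzene-1,4-diol F2. Oxidation with Ag2O (Et2O, rt) comes back to the route at 11.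

Step 3. The free ynol-ether carbinol may be lost during quench and chromatography through acid-triggered Meyer–Schuster-type rearrangement or retro-addition. The fallback sets out from 5 and the solution of 8. The lithium alkoxide is trapped in the flask with Me3SiCl (−78 → 0 °C, non-aqueous work-up, filtration through basic Al2O3) to give the silyl ether 2-hexadecyl-4-(methoxyethynyl)-3-(propan-2-yloxy)-4-[(trimethylsilyl)oxy]cyclobut-2-en-1-one F3, which resists ionisation. Thermolysis of F3 (PhMe, 110 °C) should follow the silyl-transfer variant of the same rearrangement, the Me3Si group migrating from oxygen to C6, to give 3-hexadecyl-5-methoxy-2-(propan-2-yloxy)-6-(trimethylsilyl)cyclohexa-2,5-diene-1,4-dione F4. Ipso-protodesilylation (CF3CO2H, CH2Cl2, 0 °C), which should be easy because C6 is the electron-rich α-carbon of the vinylogous ester, comes back to the route at 11.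

Step 5. The methyl ether may be lost along with the isopropyl ether, since boron can also chelate between the C4 carbonyl and the C5 methoxy oxygen, or chloride may add to the quinone. The fallback sets out from 11 and cleaves both ethers on purpose (BBr3, CH2Cl2, −78 °C → rt; H2O) to 3-hexadecyl-2,5-dihydroxycyclohexa-2,5-diene-1,4-dione F5. Acid-catalysed methanolysis (MeOH, cat. H2SO4, rt) is a vinylogous Fischer esterification that should take place at the unhindered oxygen-bearing carbon next to C6–H and not at the one next to the hexadecyl group; it comes back to the route at 12.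

Further compounds
F1 | step 4 | 2-hexadecyl-4-hydroxy-4-[(Z)-2-methoxyethenyl]-3-(propan-2-yloxy)cyclobut-2-en-1-one (racemic) | CCCCCCCCCCCCCCCCC1=C(OC(C)C)C(O)(/C=C\OC)C1=O
F2 | step 4 | 2-hexadecyl-6-methoxy-3-(propan-2-yloxy)benzene-1,4-diol | CCCCCCCCCCCCCCCCc1c(OC(C)C)c(O)cc(OC)c1O
F3 | step 3 | 2-hexadecyl-4-(methoxyethynyl)-3-(propan-2-yloxy)-4-[(trimethylsilyl)oxy]cyclobut-2-en-1-one (racemic) | CCCCCCCCCCCCCCCCC1=C(OC(C)C)C(O[Si](C)(C)C)(C#COC)C1=O
F4 | step 3 | 3-hexadecyl-5-methoxy-2-(propan-2-yloxy)-6-(trimethylsilyl)cyclohexa-2,5-diene-1,4-dione | CCCCCCCCCCCCCCCCC1=C(OC(C)C)C(=O)C([Si](C)(C)C)=C(OC)C1=O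
F5 | step 5 | 3-hexadecyl-2,5-dihydroxycyclohexa-2,5-diene-1,4-dione | CCCCCCCCCCCCCCCCC1=C(O)C(=O)C=C(O)C1=O
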